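(The readings are simulated for substances that don't exist; scatter was added.)

The easy step is to divide a reading by the charge: Thursday's 26.0 % of the first end groups at 10.0 h is 0.316 of the second end groups charged, and that share, links formed per second end group charged, I call the capture.

| setting | Wednesday's | Thursday's | east | west |
|---|---|---|---|---|
| first end groups | 0.17 M | 0.17 M | 0.17 M | 0.17 M |
| second end groups | 0.047 M | 0.14 M | 0.170 M | 0.0600 M |
| protic impurity | 0.085 M | 0.085 M | 0.0850 M | 0.0850 M |
| remark | run made earlier | run made earlier |  |  |
| time |  |  | 15 h | 5.0 h |

| run | time / h | links / % |
|---|---|---|
| Wednesday's | 0.833 | 0.3 |
| Wednesday's | 1.50 | 2.4 |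
| Wednesday's | 3.00 | 3.1 |
| Wednesday's | 6.00 | 7.2 |
| Wednesday's | 10.0 | 9.8 |
| Thursday's | 0.833 | 4.6 |
| Thursday's | 1.50 | 7.4 |
| Thursday's | 3.00 | 13.5 |
| Thursday's | 6.00 | 21.1 |
| Thursday's | 10.0 | 26.0 |

(scatter of a reading: 1 percentage point)

- the earlier runs were read with a standard deviation of 1 percentage point

- the winner by amount of links, in percent of the first end groups charged; "neither" if no more than 2 percentage points parts them (east / west / neither)
- how much links is there at the end, in percent of the first end groups charged: east
- how much links is there at the end, in percent of the first end groups charged: west

Thursday has 2.98 times Wednesday's charge of second end groups and 2.65 times its links at 10.0 h. Thursday's capture predicts 8.73 % for Wednesday, against a reading of 9.8 % with a scatter of 1 point. So I treat the second end groups as the concentration that sets the order, pseudo-first-order while the first end groups stay near their charge, and at a fixed charge of first end groups I read the capture as a function of time.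

The fraction of first end groups turned into links is the capture times the ratio of charges. That ratio is 0.276 on Wednesday, 0.824 on Thursday, 0.353 in west and 1.00 in east, just past the tested range. At Thursday's capture of 0.316 the rule asks for more links than the charge of first end groups holds once the ratio passes 3.16, and that is the border of the rule. West lies between the two runs in ratio and within their readings in time, but east's 15 h lies past the last reading at 10.0 h, so west gets a number and east a bracket:

West, capture read between Thursday's 3.00 h and 6.00 h: 0.225, so links 7.96 %

East, capture from 0.316 to 0.390 (Thursday's last slope continued), so links 31.6 % to 39.0 %

I commit to east. The forecast also says east, with 38 % (32 % to 44 %) for east and 8 % (6.5 % to 10 %) for west, having noted that “Thursday's rate falls faster than its loss of second end groups explains”.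

The flask gives east, with 35.5 % in east and 8.82 % in west, so east's capture is 0.355, inside my bracket, and west's is 0.250 against my 0.225.

    second end groups + protic impurity → quenched reagent (k = 0.155 /M/h)
    first end groups + second end groups ⇌ links + released group (K = 2.10, k = 0.432 /M/h)
    second end groups → decomposed reagent (k = 0.0576 /h)

In east half of the link-forming turnover up to 15.0 h is done by 3.35 h, and links stand at 28.5 % at 7.50 h with second end groups at 38.4 % of their charge. By 15.0 h links reach 35.5 % while second end groups fall to 17.7 %, decomposed reagent climbs from 0.0464 M to 0.0658 M, and first end groups stand at 64.5 %.

A neighbour of east with 0.68 M of second end groups has a ratio of 4.00, past the border, and Thursday's capture of 0.316 asks there for 126 % of the first end groups, more than the charge. At 15.0 h that neighbour gives 76.9 %, a capture of 0.192, with 23.1 % of the first end groups still there.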